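**Retrosynthetic overview**

1. The furan-2(5H)-one ring is built last. Its C5(H)–O corner, ring carbon C4 and the CH2 attached to C5 come from (S)-malic acid, C2/C3 from Ph3P=C=C=O, and the hydroxymethyl carbon on C4 from an alkoxymethyllithium.
2. Key disconnection: the bond between the vinylic CH of the CH2OH-bearing trisubstituted alkene and the CH2 attached to furanone C5. It is made by nickel-electrocatalytic decarboxylative alkenylation of an (E)-alkenyl iodide (C19 fragment A) with the N-acyloxyphthalimide of L-malic acid acetonide (fragment B).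
3. Enabling feature: the atoms CH2–C5H(O)–C4 of the lactone ring map onto C3–C2–C1 of malic acid. Loss of the free C4 carboxyl group as CO2 puts a primary radical exactly on that CH2, one atom away from the stereocentre, which is carried over unchanged; the dioxolanone carbonyl (future ring carbon C4) stays activated for the ring construction.
4. Fragment A: dihydro-β-ionone → terminal alkyne → carboalumination/oxirane (E-trisubstituted alkene) → malonate → CHI3/decarboxylative elimination ((E)-iodoalkene) → reduction and PMB ether.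
5. Ring order: the cyclohexene ring is bought in; a temporary 1,3-dioxolan-4-one ring is formed in step 9 and opened in step 13; the furanone ring is closed in step 14; PMB removal ends the route.

Key step: step 12

Remark on the chemistry: the SMILES is read as 5S at the lactone carbon and E at both trisubstituted alkenes (in the CH2OH-bearing alkene the CH2OH group is trans to the CH2 that leads to the lactone).

**Route**

Step 1
Reactants: 1 4-(2,6,6-trimethylcyclohex-1-en-1-yl)butan-2-one (dihydro-β-ionone)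
Product: 3 2-(but-3-yn-1-yl)-1,3,3-trimethylcyclohex-1-ene, via enol diethyl phosphate 2 (not isolated)
Conditions: LiN(i-Pr)2 (1.05 equiv), THF, −78 °C; ClP(O)(OEt)2, −78 °C to rt; LiN(i-Pr)2 (2.3 equiv), THF, −78 °C to rt; H2O
Reagents that add atoms: none
Why: Kinetic enolisation on the CH3 side, O-phosphorylation and base-induced elimination of the enol phosphate should give the terminal alkyne (methyl ketone to alkyne conversion by enol phosphate elimination).

Step 2
Reactants: 3 2-(but-3-yn-1-yl)-1,3,3-trimethylcyclohex-1-ene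
Product: 6 (3E)-4-methyl-6-(2,6,6-trimethylcyclohex-1-en-1-yl)hex-3-en-1-ol, via alkenyldimethylalane 4 (not isolated), via lithium alkenylaluminate 5 (not isolated)
Conditions: Me3Al (2.5 equiv), Cp2ZrCl2 (0.25 equiv), CH2Cl2, 0 °C to rt; removal of volatiles; n-BuLi, THF/hexane, −78 to 0 °C; oxirane, 0 °C; aq. HCl
Reagents that add atoms: trimethylaluminium C[Al](C)C; oxirane C1CO1
Why: Zirconium-catalysed syn-carboalumination (Negishi carboalumination) should place CH3 on the internal and aluminium on the terminal alkyne carbon with E geometry, and the derived aluminate should open oxirane with retention at the alkenyl carbon.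

Step 3
Reactants: 6 (3E)-4-methyl-6-(2,6,6-trimethylcyclohex-1-en-1-yl)hex-3-en-1-ol
Product: 7 2-[(3E)-6-iodo-3-methylhex-3-en-1-yl]-1,3,3-trimethylcyclohex-1-ene
Conditions: I2, PPh3, imidazole, CH2Cl2, 0 °C to rt
Reagents that add atoms: iodine II
Why: Appel-type iodination should convert the primary alcohol into the iodide by SN2 displacement without touching either alkene.

Step 4
Reactants: 7 2-[(3E)-6-iodo-3-methylhex-3-en-1-yl]-1,3,3-trimethylcyclohex-1-ene
Product: 8 diethyl 2-[(3E)-4-methyl-6-(2,6,6-trimethylcyclohex-1-en-1-yl)hex-3-en-1-yl]propanedioate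
Conditions: diethyl malonate (3 equiv), NaH (2.5 equiv), THF/DMF, 0 to 60 °C
Reagents that add atoms: diethyl malonate CCOC(=O)CC(=O)OCC
Why: Malonic ester alkylation of a primary iodide, with excess malonate to suppress dialkylation.

Step 5
Reactants: 8 diethyl 2-[(3E)-4-methyl-6-(2,6,6-trimethylcyclohex-1-en-1-yl)hex-3-en-1-yl]propanedioate
Product: 9 diethyl 2-(diiodomethyl)-2-[(3E)-4-methyl-6-(2,6,6-trimethylcyclohex-1-en-1-yl)hex-3-en-1-yl]propanedioate
Conditions: NaH (1.3 equiv), Et2O, reflux; CHI3 (1.3 equiv), reflux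
Reagents that add atoms: iodoform IC(I)I
Why: C-diiodomethylation of the malonate anion with iodoform is the established first stage of the malonate route to (E)-3-iodo-2-alkylacrylic acids, and the anion should trap the halocarbon electrophile far faster than the two alkenes do.

Step 6
Reactants: 9 diethyl 2-(diiodomethyl)-2-[(3E)-4-methyl-6-(2,6,6-trimethylcyclohex-1-en-1-yl)hex-3-en-1-yl]propanedioate
Product: 10 (2E,5E)-2-(iodomethylidene)-6-methyl-8-(2,6,6-trimethylcyclohex-1-en-1-yl)oct-5-enoic acid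
Conditions: KOH, EtOH/H2O (3:1), reflux; aq. HCl to pH 2
Reagents that add atoms: potassium hydroxide [K+].[OH-]
Why: Saponification followed by decarboxylative elimination of iodide should give the β-iodoacrylic acid with iodine trans to the remaining carboxyl group, as in the known 2-methyl case.

Step 7
Reactants: 10 (2E,5E)-2-(iodomethylidene)-6-methyl-8-(2,6,6-trimethylcyclohex-1-en-1-yl)oct-5-enoic acid
Product: 11 (2E,5E)-2-(iodomethylidene)-6-methyl-8-(2,6,6-trimethylcyclohex-1-en-1-yl)oct-5-en-1-ol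
Conditions: LiAlH4, Et2O, 0 °C; H2O, aq. NaOH
Reagents that add atoms: none
Why: Hydride reduction of the carboxylic acid to the primary allylic alcohol, as established for (E)-3-iodo-2-methylacrylic acid, with low temperature to spare the C–I bond.

Step 8
Reactants: 11 (2E,5E)-2-(iodomethylidene)-6-methyl-8-(2,6,6-trimethylcyclohex-1-en-1-yl)oct-5-en-1-ol
Product: 12 1-({[(2E,5E)-2-(iodomethylidene)-6-methyl-8-(2,6,6-trimethylcyclohex-1-en-1-yl)oct-5-en-1-yl]oxy}methyl)-4-methoxybenzene
Conditions: NaH, 4-methoxybenzyl chloride, n-Bu4NI (cat.), THF/DMF, 0 °C to rt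
Reagents that add atoms: 4-methoxybenzyl chloride COc1ccc(CCl)cc1
Why: Williamson etherification; the alkenyl iodide has no hydrogen on the neighbouring alkene carbon, so base-induced elimination to an alkyne cannot occur.

Step 9
Reactants: 13 (2S)-2-hydroxybutanedioic acid (L-malic acid)
Product: 14 2-[(4S)-2,2-dimethyl-5-oxo-1,3-dioxolan-4-yl]acetic acid
Conditions: 2,2-dimethoxypropane, p-TsOH (cat.), rt
Reagents that add atoms: 2,2-dimethoxypropane COC(C)(C)OC
Why: Acid-catalysed transketalisation should engage the α-hydroxy acid selectively as the five-membered 1,3-dioxolan-4-one and leave the β-carboxyl group free, without touching the stereocentre.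

Step 10
Reactants: 14 2-[(4S)-2,2-dimethyl-5-oxo-1,3-dioxolan-4-yl]acetic acid
Product: 15 1,3-dioxo-1,3-dihydro-2H-isoindol-2-yl 2-[(4S)-2,2-dimethyl-5-oxo-1,3-dioxolan-4-yl]acetate
Conditions: N-hydroxyphthalimide, N,N′-diisopropylcarbodiimide, DMAP (cat.), CH2Cl2, rt
Reagents that add atoms: N-hydroxyphthalimide O=C1c2ccccc2C(=O)N1O
Why: Carbodiimide (Steglich-type) esterification should give the redox-active N-acyloxyphthalimide.

Step 11
Reactants: 16 (tributylstannyl)methanol
Product: 17 tributyl{[(4-methoxyphenyl)methoxy]methyl}stannane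
Conditions: NaH, 4-methoxybenzyl chloride, n-Bu4NI (cat.), THF/DMF, 0 °C to rt
Reagents that add atoms: 4-methoxybenzyl chloride COc1ccc(CCl)cc1
Why: Williamson etherification gives the stannane precursor of an α-alkoxymethyl carbanion.

Step 12
Reactants: 12 1-({[(2E,5E)-2-(iodomethylidene)-6-methyl-8-(2,6,6-trimethylcyclohex-1-en-1-yl)oct-5-en-1-yl]oxy}methyl)-4-methoxybenzene (fragment A); 15 1,3-dioxo-1,3-dihydro-2H-isoindol-2-yl 2-[(4S)-2,2-dimethyl-5-oxo-1,3-dioxolan-4-yl]acetate (fragment B)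
Product: 19 (5S)-5-[(2E,6E)-3-{[(4-methoxyphenyl)methoxy]methyl}-7-methyl-9-(2,6,6-trimethylcyclohex-1-en-1-yl)nona-2,6-dien-1-yl]-2,2-dimethyl-1,3-dioxolan-4-one, via dioxolanonylmethyl radical 18 (not isolated)
Conditions: 15 (1.5 equiv), NiCl2·6H2O (10 mol %), 2,2′-bipyridine (10 mol %), AgNO3 (0.3 equiv), DMF, undivided cell, Mg anode, reticulated vitreous carbon cathode, constant current, rt
Reagents that add atoms: none
Why: Cathodically generated low-valent nickel–bipyridine should insert into the C–I bond of 12 with retention of alkene geometry, while single-electron reduction of 15 expels phthalimide anion and CO2 to give primary radical 18, whose capture at nickel and reductive elimination from a trivalent nickel centre forms the C(sp2)–C(sp3) bond. The closest known reaction type is the nickel-electrocatalytic decarboxylative alkenylation of redox-active esters with alkenyl iodides on a silver-modified cathode, as used for trisubstituted alkenes of polyene terpenoids. No ring is closed and no stereocentre is created: the radical site is the CH2 next to the dioxolanone stereocentre, which never becomes trigonal, so the S configuration from L-malic acid should be carried through unchanged. The step needs cross-coupling over homo-coupling and retention of the E geometry, which the stereospecific oxidative addition of a non-conjugated alkenyl iodide and fast radical capture should secure. A 1,2-shift or β-scission of 18 is not expected, because its β-substituents are only an ether oxygen and an ester-type carbonyl, both poor radical acceptors and poor leaving groups.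

Step 13
Reactants: 19 (5S)-5-[(2E,6E)-3-{[(4-methoxyphenyl)methoxy]methyl}-7-methyl-9-(2,6,6-trimethylcyclohex-1-en-1-yl)nona-2,6-dien-1-yl]-2,2-dimethyl-1,3-dioxolan-4-one; 17 tributyl{[(4-methoxyphenyl)methoxy]methyl}stannane
Product: 22 (3S,5E,9E)-3-hydroxy-1-[(4-methoxyphenyl)methoxy]-6-{[(4-methoxyphenyl)methoxy]methyl}-10-methyl-12-(2,6,6-trimethylcyclohex-1-en-1-yl)dodeca-5,9-dien-2-one, via alkoxymethyllithium 20 (not isolated), via lithium hemiketal alkoxide 21 (not isolated)
Conditions: 17 (1.5 equiv), n-BuLi (1.4 equiv), THF, −78 °C; then 19, −78 °C; AcOH, −78 °C to rt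
Reagents that add atoms: none
Why: Tin–lithium exchange gives the α-alkoxymethyllithium, which should add once to the activated dioxolanone carbonyl (organolithium mono-addition to a lactone-type ester); the cyclic hemiketal alkoxide persists at −78 °C and collapses only on protonation to the α-hydroxy ketone and acetone, so over-addition is avoided and the stereocentre is not exposed to base as a ketone.

Step 14
Reactants: 22 (3S,5E,9E)-3-hydroxy-1-[(4-methoxyphenyl)methoxy]-6-{[(4-methoxyphenyl)methoxy]methyl}-10-methyl-12-(2,6,6-trimethylcyclohex-1-en-1-yl)dodeca-5,9-dien-2-one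
Product: 24 (5S)-4-{[(4-methoxyphenyl)methoxy]methyl}-5-[(2E,6E)-3-{[(4-methoxyphenyl)methoxy]methyl}-7-methyl-9-(2,6,6-trimethylcyclohex-1-en-1-yl)nona-2,6-dien-1-yl]furan-2(5H)-one, via ester ylide 23 (not isolated)
Conditions: Ph3P=C=C=O (1.2 equiv), toluene, 80 °C
Reagents that add atoms: (triphenylphosphoranylidene)ketene O=C=C=P(c1ccccc1)(c1ccccc1)c1ccccc1
Why: Addition of the secondary hydroxyl group to the ketene ylide gives a stabilised ester ylide that should close the five-membered lactone by intramolecular Wittig olefination of the neighbouring ketone, under neutral conditions that leave the C5 stereocentre intact.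

Step 15
Reactants: 24 (5S)-4-{[(4-methoxyphenyl)methoxy]methyl}-5-[(2E,6E)-3-{[(4-methoxyphenyl)methoxy]methyl}-7-methyl-9-(2,6,6-trimethylcyclohex-1-en-1-yl)nona-2,6-dien-1-yl]furan-2(5H)-one
Product: 25 (5S)-4-(hydroxymethyl)-5-[(2E,6E)-3-(hydroxymethyl)-7-methyl-9-(2,6,6-trimethylcyclohex-1-en-1-yl)nona-2,6-dien-1-yl]furan-2(5H)-one
Conditions: DDQ (2.6 equiv), CH2Cl2/aq. Na2HPO4–NaH2PO4 buffer (pH 7), 0 °C
Reagents that add atoms: none
Why: Oxidative cleavage of both 4-methoxybenzyl ethers by DDQ (hydride abstraction, then hydrolysis) in a buffered medium should spare the furanone C5–H and the acid-sensitive polyene.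

**Compound list**

1 | 4-(2,6,6-trimethylcyclohex-1-en-1-yl)butan-2-one (dihydro-β-ionone) | CC1=C(CCC(C)=O)C(C)(C)CCC1 | starting material
2 | diethyl 4-(2,6,6-trimethylcyclohex-1-en-1-yl)but-1-en-2-yl phosphate | CC1=C(CCC(=C)OP(=O)(OCC)OCC)C(C)(C)CCC1 | intermediate
3 | 2-(but-3-yn-1-yl)-1,3,3-trimethylcyclohex-1-ene | CC1=C(CCC#C)C(C)(C)CCC1 | intermediate
4 | dimethyl[(1E)-2-methyl-4-(2,6,6-trimethylcyclohex-1-en-1-yl)but-1-en-1-yl]alane | CC1=C(CC/C(C)=C/[Al](C)C)C(C)(C)CCC1 | intermediate
5 | lithium butyl(dimethyl)[(1E)-2-methyl-4-(2,6,6-trimethylcyclohex-1-en-1-yl)but-1-en-1-yl]aluminate | [Li+].CC1=C(CC/C(C)=C/[Al-](C)(C)CCCC)C(C)(C)CCC1 | intermediate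
6 | (3E)-4-methyl-6-(2,6,6-trimethylcyclohex-1-en-1-yl)hex-3-en-1-ol | CC1=C(CC/C(C)=C/CCO)C(C)(C)CCC1 | intermediate
7 | 2-[(3E)-6-iodo-3-methylhex-3-en-1-yl]-1,3,3-trimethylcyclohex-1-ene | CC1=C(CC/C(C)=C/CCI)C(C)(C)CCC1 | intermediate
8 | diethyl 2-[(3E)-4-methyl-6-(2,6,6-trimethylcyclohex-1-en-1-yl)hex-3-en-1-yl]propanedioate | CC1=C(CC/C(C)=C/CCC(C(=O)OCC)C(=O)OCC)C(C)(C)CCC1 | intermediate
9 | diethyl 2-(diiodomethyl)-2-[(3E)-4-methyl-6-(2,6,6-trimethylcyclohex-1-en-1-yl)hex-3-en-1-yl]propanedioate | CC1=C(CC/C(C)=C/CCC(C(I)I)(C(=O)OCC)C(=O)OCC)C(C)(C)CCC1 | intermediate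
10 | (2E,5E)-2-(iodomethylidene)-6-methyl-8-(2,6,6-trimethylcyclohex-1-en-1-yl)oct-5-enoic acid | CC1=C(CC/C(C)=C/CC/C(=C\I)C(=O)O)C(C)(C)CCC1 | intermediate
11 | (2E,5E)-2-(iodomethylidene)-6-methyl-8-(2,6,6-trimethylcyclohex-1-en-1-yl)oct-5-en-1-ol | CC1=C(CC/C(C)=C/CC/C(=C\I)CO)C(C)(C)CCC1 | intermediate
12 | 1-({[(2E,5E)-2-(iodomethylidene)-6-methyl-8-(2,6,6-trimethylcyclohex-1-en-1-yl)oct-5-en-1-yl]oxy}methyl)-4-methoxybenzene | CC1=C(CC/C(C)=C/CC/C(=C\I)COCc2ccc(OC)cc2)C(C)(C)CCC1 | intermediate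
13 | (2S)-2-hydroxybutanedioic acid (L-malic acid) | O[C@@H](CC(=O)O)C(=O)O | starting material
14 | 2-[(4S)-2,2-dimethyl-5-oxo-1,3-dioxolan-4-yl]acetic acid | OC(=O)C[C@@H]1OC(C)(C)OC1=O | intermediate
15 | 1,3-dioxo-1,3-dihydro-2H-isoindol-2-yl 2-[(4S)-2,2-dimethyl-5-oxo-1,3-dioxolan-4-yl]acetate | O=C(C[C@@H]1OC(C)(C)OC1=O)ON1C(=O)c2ccccc2C1=O | intermediate
16 | (tributylstannyl)methanol | CCCC[Sn](CCCC)(CCCC)CO | starting material
17 | tributyl{[(4-methoxyphenyl)methoxy]methyl}stannane | CCCC[Sn](CCCC)(CCCC)COCc1ccc(OC)cc1 | intermediate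
18 | [(4S)-2,2-dimethyl-5-oxo-1,3-dioxolan-4-yl]methyl radical | [CH2][C@@H]1OC(C)(C)OC1=O | intermediate
19 | (5S)-5-[(2E,6E)-3-{[(4-methoxyphenyl)methoxy]methyl}-7-methyl-9-(2,6,6-trimethylcyclohex-1-en-1-yl)nona-2,6-dien-1-yl]-2,2-dimethyl-1,3-dioxolan-4-one | CC1=C(CC/C(C)=C/CC/C(=C\C[C@@H]2OC(C)(C)OC2=O)COCc2ccc(OC)cc2)C(C)(C)CCC1 | intermediate
20 | {[(4-methoxyphenyl)methoxy]methyl}lithium | [Li]COCc1ccc(OC)cc1 | intermediate
21 | lithium (5S)-4-{[(4-methoxyphenyl)methoxy]methyl}-5-[(2E,6E)-3-{[(4-methoxyphenyl)methoxy]methyl}-7-methyl-9-(2,6,6-trimethylcyclohex-1-en-1-yl)nona-2,6-dien-1-yl]-2,2-dimethyl-1,3-dioxolan-4-olate (either configuration at C4) | [Li+].CC1=C(CC/C(C)=C/CC/C(=C\C[C@@H]2OC(C)(C)OC2([O-])COCc2ccc(OC)cc2)COCc2ccc(OC)cc2)C(C)(C)CCC1 | intermediate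
22 | (3S,5E,9E)-3-hydroxy-1-[(4-methoxyphenyl)methoxy]-6-{[(4-methoxyphenyl)methoxy]methyl}-10-methyl-12-(2,6,6-trimethylcyclohex-1-en-1-yl)dodeca-5,9-dien-2-one | CC1=C(CC/C(C)=C/CC/C(=C\C[C@H](O)C(=O)COCc2ccc(OC)cc2)COCc2ccc(OC)cc2)C(C)(C)CCC1 | intermediate
23 | (3S,5E,9E)-1-[(4-methoxyphenyl)methoxy]-6-{[(4-methoxyphenyl)methoxy]methyl}-10-methyl-2-oxo-12-(2,6,6-trimethylcyclohex-1-en-1-yl)dodeca-5,9-dien-3-yl (triphenyl-λ5-phosphanylidene)acetate | CC1=C(CC/C(C)=C/CC/C(=C\C[C@H](OC(=O)C=P(c2ccccc2)(c2ccccc2)c2ccccc2)C(=O)COCc2ccc(OC)cc2)COCc2ccc(OC)cc2)C(C)(C)CCC1 | intermediate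
24 | (5S)-4-{[(4-methoxyphenyl)methoxy]methyl}-5-[(2E,6E)-3-{[(4-methoxyphenyl)methoxy]methyl}-7-methyl-9-(2,6,6-trimethylcyclohex-1-en-1-yl)nona-2,6-dien-1-yl]furan-2(5H)-one | CC1=C(CC/C(C)=C/CC/C(=C\C[C@@H]2OC(=O)C=C2COCc2ccc(OC)cc2)COCc2ccc(OC)cc2)C(C)(C)CCC1 | intermediate
25 | (5S)-4-(hydroxymethyl)-5-[(2E,6E)-3-(hydroxymethyl)-7-methyl-9-(2,6,6-trimethylcyclohex-1-en-1-yl)nona-2,6-dien-1-yl]furan-2(5H)-one | CC1=C(CC/C(C)=C/CC/C(=C\C[C@@H]2OC(=O)C=C2CO)CO)C(C)(C)CCC1 | target

**Step count and risks**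

Total step count: 15. Longest linear sequence: 12 steps (steps 1–8, then 12–15).

Steps most likely to fail:

Step 12. Reduction of the redox-active ester may outpace oxidative addition, so that the radical is lost to hydrogen abstraction or dimerisation; the alkenyl iodide may be protodeiodinated, or the alkene geometry may erode at the alkenylnickel stage. The fallback replaces the radical coupling by a polar epoxide opening; it sets out from 12 and comes back at 19. Iodine–lithium exchange of 12 (t-BuLi, Et2O, −78 °C) would give the alkenyllithium F1, and MgBr2·OEt2 would convert it into the alkenylmagnesium bromide F2. With CuI (cat.) this should open commercial methyl (2S)-oxirane-2-carboxylate at its CH2 carbon to give the methyl (2S)-2-hydroxy ester F3, with the same bond formed, the alkene geometry retained and the stereocentre supplied by the epoxide. Saponification (LiOH, THF/H2O) would give the hydroxy acid F4, and 2,2-dimethoxypropane with pyridinium p-toluenesulfonate would close the dioxolanone 19.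

Step 13. The organolithium may enolise the dioxolanone instead of adding (loss of configurational purity at the carbinol carbon and recovered material), or the tetrahedral intermediate may collapse before the quench and lead to double addition. The fallback passes through an N-methoxy-N-methyl amide; it sets out from 19 and comes back at 22. Me(MeO)NH·HCl and i-PrMgCl (THF, −20 °C) should open 19 to the hydroxy N-methoxy-N-methyl amide F5; Et3SiCl/imidazole would give the triethylsilyl ether F6; addition of 20 (from 17 and n-BuLi, −78 °C) would give the α-silyloxy ketone F7; HF·pyridine in THF would release 22.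

Step 14. Intramolecular Wittig closure onto the α,α′-dioxygenated ketone may be slow, and at the temperature then needed a base-mediated α-ketol shift or epimerisation at the carbinol carbon may compete. The fallback separates acylation and olefination; it sets out from 22 and comes back at 24. Esterification of 22 with (diethoxyphosphoryl)acetic acid (N,N′-diisopropylcarbodiimide, DMAP cat., CH2Cl2) would give the phosphonoacetate F8, and intramolecular Horner–Wadsworth–Emmons olefination with LiCl/i-Pr2NEt in MeCN at rt should give 24.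

Further compounds

F1 | step 12 | [(1E,5E)-2-{[(4-methoxyphenyl)methoxy]methyl}-6-methyl-8-(2,6,6-trimethylcyclohex-1-en-1-yl)octa-1,5-dien-1-yl]lithium | CC1=C(CC/C(C)=C/CC/C(=C\[Li])COCc2ccc(OC)cc2)C(C)(C)CCC1
F2 | step 12 | bromo[(1E,5E)-2-{[(4-methoxyphenyl)methoxy]methyl}-6-methyl-8-(2,6,6-trimethylcyclohex-1-en-1-yl)octa-1,5-dien-1-yl]magnesium | CC1=C(CC/C(C)=C/CC/C(=C\[Mg]Br)COCc2ccc(OC)cc2)C(C)(C)CCC1
F3 | step 12 | methyl (2S,4E,8E)-2-hydroxy-5-{[(4-methoxyphenyl)methoxy]methyl}-9-methyl-11-(2,6,6-trimethylcyclohex-1-en-1-yl)undeca-4,8-dienoate | CC1=C(CC/C(C)=C/CC/C(=C\C[C@H](O)C(=O)OC)COCc2ccc(OC)cc2)C(C)(C)CCC1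
F4 | step 12 | (2S,4E,8E)-2-hydroxy-5-{[(4-methoxyphenyl)methoxy]methyl}-9-methyl-11-(2,6,6-trimethylcyclohex-1-en-1-yl)undeca-4,8-dienoic acid | CC1=C(CC/C(C)=C/CC/C(=C\C[C@H](O)C(=O)O)COCc2ccc(OC)cc2)C(C)(C)CCC1
F5 | step 13 | (2S,4E,8E)-2-hydroxy-N-methoxy-5-{[(4-methoxyphenyl)methoxy]methyl}-N,9-dimethyl-11-(2,6,6-trimethylcyclohex-1-en-1-yl)undeca-4,8-dienamide | CC1=C(CC/C(C)=C/CC/C(=C\C[C@H](O)C(=O)N(C)OC)COCc2ccc(OC)cc2)C(C)(C)CCC1
F6 | step 13 | (2S,4E,8E)-N-methoxy-5-{[(4-methoxyphenyl)methoxy]methyl}-N,9-dimethyl-2-[(triethylsilyl)oxy]-11-(2,6,6-trimethylcyclohex-1-en-1-yl)undeca-4,8-dienamide | CC1=C(CC/C(C)=C/CC/C(=C\C[C@H](O[Si](CC)(CC)CC)C(=O)N(C)OC)COCc2ccc(OC)cc2)C(C)(C)CCC1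
F7 | step 13 | (3S,5E,9E)-1-[(4-methoxyphenyl)methoxy]-6-{[(4-methoxyphenyl)methoxy]methyl}-10-methyl-3-[(triethylsilyl)oxy]-12-(2,6,6-trimethylcyclohex-1-en-1-yl)dodeca-5,9-dien-2-one | CC1=C(CC/C(C)=C/CC/C(=C\C[C@H](O[Si](CC)(CC)CC)C(=O)COCc2ccc(OC)cc2)COCc2ccc(OC)cc2)C(C)(C)CCC1
F8 | step 14 | (3S,5E,9E)-1-[(4-methoxyphenyl)methoxy]-6-{[(4-methoxyphenyl)methoxy]methyl}-10-methyl-2-oxo-12-(2,6,6-trimethylcyclohex-1-en-1-yl)dodeca-5,9-dien-3-yl (diethoxyphosphoryl)acetate | CC1=C(CC/C(C)=C/CC/C(=C\C[C@H](OC(=O)CP(=O)(OCC)OCC)C(=O)COCc2ccc(OC)cc2)COCc2ccc(OC)cc2)C(C)(C)CCC1
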